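## Retrosynthetic overview

1. Target (locants: lactone O1–C2–C3, carbocycle C3a–C4–C5–C6–C7–C8–C8a) ⇐ desilylation at O5, isobutyrylation of C8–OH and hydroxyl-directed reduction of a C8 ketone ⇐ α-hydroxy-β-diketone in which C7 carries OH and the (E)-butenoyl group.
2. Key disconnection C6–C7 by an α-ketol (acyloin) 1,2-shift: the seven-membered carbocycle comes from the cyclohexane C3a–C4–C5–C6–C8–C8a that carries at C8 a tertiary OH and a 2-oxopent-3-enoyl chain; C6 migrates from C8 to the first chain carbonyl, which becomes ring atom C7.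
3. Enabling feature: C7 is a fully substituted carbinol carbon between the oxygenated ring carbon C8 and the exocyclic butenoyl C=O (a tertiary α-ketol); of the two ring carbons on C8 only C6 is a good migrating group, because C8a carries the lactone oxygen.
4. Diketone chain ⇐ C8 ketone + lithiated (E)-1-diazopent-3-en-2-one, then oxidation of the diazo carbon; C8 ketone ⇐ (R)-carvone (isopropenyl → acrylic acid; C8a–O by enolate iodination and carboxylate displacement; C5–OH and C6–H by Luche reduction and hydroboration).
5. Ring order: cyclohexene ring of carvone (purchased) → cis-fused γ-lactone (step 3) → seven-membered carbocycle by one-carbon ring expansion (step 11).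

Key step: step 11

Remark: locants in the Why lines are those of the target (in the six-membered intermediates C7 is absent and C6 is bonded to C8); α is the face carrying the lactone bonds C8a–O1 and C3a–C3, β the opposite face; dimethyldioxirane is taken as a freshly prepared acetone solution.

## Route

Step 1
Reactants: 1 (R)-(−)-carvone
Product: 2 10-hydroxycarvone
Conditions: SeO2 (0.3 equiv), t-BuOOH (70% aq, 2 equiv), salicylic acid (cat.), CH2Cl2, rt
Reagents that add atoms: selenium dioxide, O=[Se]=O (catalytic oxygen carrier); tert-butyl hydroperoxide, CC(C)(C)OO (stoichiometric oxygen source)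
Why: SeO2/t-BuOOH allylic oxidation (ene reaction then [2,3]-shift) should functionalise the methyl of the electron-rich 1,1-disubstituted alkene while the deactivated enone alkene is left alone; no stereocentre is touched.

Step 2
Reactants: 2 10-hydroxycarvone
Product: 4 acrylic acid, via enal 3 (not isolated)
Conditions: TEMPO (0.2 equiv), PhI(OAc)2 (2.5 equiv), MeCN/H2O 1:1, rt
Reagents that add atoms: water, O
Why: Oxoammonium (TEMPO) oxidation in wet acetonitrile should take the primary allylic alcohol through the enal and its hydrate to the acrylic acid without affecting the enone.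

Step 3
Reactants: 4 acrylic acid
Product: 6 enone lactone, via iodo acid 5 (not isolated)
Conditions: LDA (2.2 equiv), THF, −78 °C; I2 (1.05 equiv), −78 °C → rt
Reagents that add atoms: none
Why: Kinetic α′-deprotonation of the enone (its only enolisable position) gives the carboxylate/dienolate dianion, α-iodination should occur anti to the ring substituent (β face), and intramolecular SN2 displacement by the carboxylate (5-exo-tet, inversion) then places the lactone oxygen α at C8a, cis to the C3a side chain.

Step 4
Reactants: 6 enone lactone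
Product: 7 selenide
Conditions: PhSeH (1.05 equiv), Et3N (0.1 equiv), CH2Cl2, 0 °C
Reagents that add atoms: benzeneselenol, [SeH]c1ccccc1
Why: Base-catalysed seleno-Michael addition should mask the unhindered exocyclic acrylate, which would not survive borane, while addition to the β-substituted enone is reversible and not retained; the new C3 centre is removed again in step 6.

Step 5
Reactants: 7 selenide
Product: 8 allylic alcohol
Conditions: NaBH4 (1.0 equiv), CeCl3·7H2O (1.1 equiv), MeOH, −40 °C
Reagents that add atoms: none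
Why: Luche 1,2-reduction; hydride should add to C8 from the convex β face, anti to the adjacent C8a–O bond (Felkin–Anh), so that the new C8 hydroxyl is α, cis to the lactone oxygen.

Step 6
Reactants: 8 allylic alcohol
Product: 11 diol lactone, via bis-borane 9 (not isolated), via selenoxide 10 (not isolated)
Conditions: BH3·THF (3 equiv), THF, 0 °C → rt; then 30% H2O2, aq NaHCO3, 0 °C → rt
Reagents that add atoms: hydrogen peroxide, OO
Why: Hydroboration should place boron on the less substituted C5 and add H and B syn from the β face (anti to the allylic C8–O group and convex), so oxidation with retention gives β-OH at C5 trans to the α-methyl at C6; the same peroxide oxidises the selenide, and selenoxide syn-elimination restores the α-methylene lactone.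

Step 7
Reactants: 11 diol lactone
Product: 12 mono-TBS ether
Conditions: TBSCl (1.1 equiv), imidazole (2.5 equiv), DMF, 0 °C
Reagents that add atoms: tert-butyldimethylsilyl chloride, CC(C)(C)[Si](C)(C)Cl
Why: Silylation should discriminate the two secondary alcohols on steric grounds, since the C8 hydroxyl is flanked by two cis substituents (C6-Me and C8a–O) whereas the C5 hydroxyl is open.

Step 8
Reactants: 12 mono-TBS ether
Product: 13 keto lactone
Conditions: Dess–Martin periodinane (1.3 equiv), CH2Cl2, rt
Reagents that add atoms: none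
Why: Dess–Martin oxidation of the remaining secondary alcohol under near-neutral conditions should give the C8 ketone without epimerising C6 or C8a.

Step 9
Reactants: 14 (E)-pent-3-en-2-one
Product: 16 diazo enone, via trifluoroacetyl diketone 15 (not isolated)
Conditions: LiHMDS (1.1 equiv), THF, −78 °C; CF3CO2CH2CF3 (1.2 equiv); then 4-acetamidobenzenesulfonyl azide (1.5 equiv), Et3N (1.5 equiv), H2O (1 equiv), MeCN, rt
Reagents that add atoms: 4-acetamidobenzenesulfonyl azide, CC(=O)Nc1ccc(cc1)S(=O)(=O)N=[N+]=[N-]
Why: Detrifluoroacetylative diazo transfer: kinetic trifluoroacetylation of the methyl group activates it for diazo transfer with loss of the trifluoroacetyl group, the standard access to diazomethyl enones that avoids pyrazoline formation.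

Step 10
Reactants: 13 keto lactone; 16 diazo enone
Product: 17 diazo alcohol
Conditions: LiHMDS (1.2 equiv), 16 (1.3 equiv), THF, −78 °C; then 13, −78 °C; AcOH quench at −78 °C
Reagents that add atoms: none
Why: Aldol-type addition of the lithiated diazo ketone to the C8 ketone; attack should come from the β face, opposite the lactone ring and the pseudo-axial C3a–C3 bond that blocks the α trajectory, so the new tertiary centre carries the carbon chain β and the hydroxyl α.

Step 11
Reactants: 17 diazo alcohol
Product: 19 ring-expanded hydroxy diketone, via vicinal diketone 18 (not isolated)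
Conditions: dimethyldioxirane (1.1 equiv, acetone), −78 → −20 °C; volatiles removed cold; then Sc(OTf)3 (10 mol %), 4 Å MS, CH2Cl2, 0 °C → rt
Reagents that add atoms: dimethyldioxirane, CC1(C)OO1
Why: Dimethyldioxirane converts the diazo carbon into a ketone with loss of N2, giving a tertiary alcohol attached to a 1,2-diketone; Sc(III) chelates the hydroxyl and the adjacent carbonyl and triggers an α-ketol (acyloin) 1,2-shift in which the ring bond C8–C6 migrates to that carbonyl carbon, which becomes ring atom C7 while the old carbinol carbon becomes the C8 ketone. The closest known reaction type is the Lewis-acid-catalysed α-ketol rearrangement of β-hydroxy-α-dicarbonyl compounds and the ring-expanding acyloin shift of 1-acylcycloalkanols (D-homoannulation). No ring is closed by cyclisation: the seven-membered carbocycle arises by one-carbon ring expansion of the cyclohexane through a suprafacial 1,2-alkyl shift with retention at the migrating C6. The new quaternary stereocentre C7 is controlled by relay from the carbinol configuration set in step 10: in the syn-periplanar chelate C6 adds to the carbonyl face that leaves the new hydroxyl α and the butenoyl group β. The step needs migration of C6 and not of C8a, which the electron-withdrawing lactone oxygen on C8a secures, and it needs the equilibrium on the ring-expanded side, which is driven by turning a 1,2-diketone into a 1,3-diketone and by relief of the axial hydroxyl's 1,3-diaxial strain.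

Step 12
Reactants: 19 ring-expanded hydroxy diketone
Product: 20 diol
Conditions: Me4NBH(OAc)3 (3 equiv), MeCN/AcOH 2:1, −30 °C
Reagents that add atoms: none
Why: Hydroxyl-directed triacetoxyborohydride reduction (Evans–Saksena type): the borohydride exchanges onto the α C7–OH and should deliver hydride to the α face of the adjacent, more electrophilic C8 ketone, giving the β C8–OH (trans-diol) while the conjugated ketone and both Michael acceptors are spared.

Step 13
Reactants: 20 diol
Product: 21 isobutyrate
Conditions: isobutyric anhydride (2 equiv), Et3N (3 equiv), DMAP (0.2 equiv), CH2Cl2, 0 °C → rt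
Reagents that add atoms: isobutyric anhydride, CC(C)C(=O)OC(=O)C(C)C
Why: DMAP-catalysed acylation should esterify the only secondary alcohol (C8–OH), the tertiary C7–OH being too hindered to react.

Step 14
Reactants: 21 isobutyrate
Product: 22 target CNP0123946.1
Conditions: HF·pyridine, pyridine/THF, 0 °C → rt
Reagents that add atoms: none
Why: Fluoride-mediated desilylation under buffered, mildly acidic conditions should free the C5 hydroxyl without acyl migration, retro-aldol cleavage or attack on the lactone, ester and enone.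

## Compound list

1 | (R)-(−)-carvone, (5R)-2-methyl-5-(prop-1-en-2-yl)cyclohex-2-en-1-one | O=C1C(C)=CC[C@@H](C(C)=C)C1 | starting material
2 | 10-hydroxycarvone, (5R)-5-(3-hydroxyprop-1-en-2-yl)-2-methylcyclohex-2-en-1-one | O=C1C(C)=CC[C@@H](C(=C)CO)C1 | intermediate
3 | enal, 2-[(1R)-4-methyl-5-oxocyclohex-3-en-1-yl]prop-2-enal | O=C1C(C)=CC[C@@H](C(=C)C=O)C1 | intermediate
4 | acrylic acid, 2-[(1R)-4-methyl-5-oxocyclohex-3-en-1-yl]prop-2-enoic acid | O=C1C(C)=CC[C@@H](C(=C)C(=O)O)C1 | intermediate
5 | iodo acid, 2-[(1S,6S)-6-iodo-4-methyl-5-oxocyclohex-3-en-1-yl]prop-2-enoic acid (iodine trans to the side chain; lithium carboxylate in the flask) | O=C1C(C)=CC[C@@H](C(=C)C(=O)O)[C@@H]1I | intermediate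
6 | enone lactone, (3aS,7aR)-6-methyl-3-methylidene-3a,4-dihydro-1-benzofuran-2,7(3H,7aH)-dione (cis-fused) | C=C1C(=O)O[C@@H]2[C@H]1CC=C(C)C2=O | intermediate
7 | selenide, (3aS,7aR)-6-methyl-3-[(phenylselanyl)methyl]-3a,4-dihydro-1-benzofuran-2,7(3H,7aH)-dione (C3 epimers) | O=C1O[C@@H]2[C@@H](CC=C(C)C2=O)C1C[Se]c1ccccc1 | intermediate
8 | allylic alcohol, (3aS,7S,7aR)-7-hydroxy-6-methyl-3-[(phenylselanyl)methyl]-3a,4,7,7a-tetrahydro-1-benzofuran-2(3H)-one (C3 epimers) | O=C1O[C@@H]2[C@@H](CC=C(C)[C@@H]2O)C1C[Se]c1ccccc1 | intermediate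
9 | bis-borane, 5β-boranyl-7α-boranyloxy-6α-methyl derivative of the selenide lactone | O=C1O[C@@H]2[C@@H](C[C@@H]([BH2])[C@H](C)[C@@H]2O[BH2])C1C[Se]c1ccccc1 | intermediate
10 | selenoxide, 5β,7α-dihydroxy-6α-methyl-3-[(phenylseleninyl)methyl] lactone | O=C1O[C@@H]2[C@@H](C[C@@H](O)[C@H](C)[C@@H]2O)C1C[Se](=O)c1ccccc1 | intermediate
11 | diol lactone, (3aS,5R,6S,7S,7aR)-5,7-dihydroxy-6-methyl-3-methylidenehexahydro-1-benzofuran-2(3H)-one | C=C1C(=O)O[C@@H]2[C@H]1C[C@@H](O)[C@H](C)[C@@H]2O | intermediate
12 | mono-TBS ether, (3aS,5R,6R,7S,7aR)-5-[(tert-butyldimethylsilyl)oxy]-7-hydroxy-6-methyl-3-methylidenehexahydro-1-benzofuran-2(3H)-one | C=C1C(=O)O[C@@H]2[C@H]1C[C@@H](O[Si](C)(C)C(C)(C)C)[C@H](C)[C@@H]2O | intermediate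
13 | keto lactone, (3aS,5R,6S,7aR)-5-[(tert-butyldimethylsilyl)oxy]-6-methyl-3-methylidenehexahydro-1-benzofuran-2,7-dione | C=C1C(=O)O[C@@H]2[C@H]1C[C@@H](O[Si](C)(C)C(C)(C)C)[C@H](C)C2=O | intermediate
14 | (E)-pent-3-en-2-one | C/C=C/C(C)=O | starting material
15 | trifluoroacetyl diketone, (5E)-1,1,1-trifluorohept-5-ene-2,4-dione | C/C=C/C(=O)CC(=O)C(F)(F)F | intermediate
16 | diazo enone, (3E)-1-diazopent-3-en-2-one | C/C=C/C(=O)C=[N+]=[N-] | intermediate
17 | diazo alcohol, (3aS,5R,6S,7R,7aR)-5-[(tert-butyldimethylsilyl)oxy]-7-[(3E)-1-diazo-2-oxopent-3-en-1-yl]-7-hydroxy-6-methyl-3-methylidenehexahydro-1-benzofuran-2(3H)-one | C=C1C(=O)O[C@@H]2[C@H]1C[C@@H](O[Si](C)(C)C(C)(C)C)[C@H](C)[C@@]2(O)C(=[N+]=[N-])C(=O)/C=C/C | intermediate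
18 | vicinal diketone, (3aS,5R,6S,7S,7aR)-5-[(tert-butyldimethylsilyl)oxy]-7-hydroxy-6-methyl-3-methylidene-7-[(3E)-2-oxopent-3-enoyl]hexahydro-1-benzofuran-2(3H)-one | C=C1C(=O)O[C@@H]2[C@H]1C[C@@H](O[Si](C)(C)C(C)(C)C)[C@H](C)[C@@]2(O)C(=O)C(=O)/C=C/C | intermediate
19 | ring-expanded hydroxy diketone, (3aS,5R,6S,7R,8aR)-7-[(2E)-but-2-enoyl]-5-[(tert-butyldimethylsilyl)oxy]-7-hydroxy-6-methyl-3-methylidenehexahydro-2H-cyclohepta[b]furan-2,8(3H)-dione | C=C1C(=O)O[C@@H]2[C@H]1C[C@@H](O[Si](C)(C)C(C)(C)C)[C@H](C)[C@@](O)(C(=O)/C=C/C)C2=O | intermediate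
20 | diol, (3aS,5R,6S,7S,8S,8aR)-7-[(2E)-but-2-enoyl]-5-[(tert-butyldimethylsilyl)oxy]-7,8-dihydroxy-6-methyl-3-methylideneoctahydro-2H-cyclohepta[b]furan-2-one | C=C1C(=O)O[C@@H]2[C@H]1C[C@@H](O[Si](C)(C)C(C)(C)C)[C@H](C)[C@@](O)(C(=O)/C=C/C)[C@H]2O | intermediate
21 | isobutyrate, (3aS,5R,6S,7S,8S,8aR)-7-[(2E)-but-2-enoyl]-5-[(tert-butyldimethylsilyl)oxy]-7-hydroxy-6-methyl-3-methylidene-2-oxooctahydro-2H-cyclohepta[b]furan-8-yl 2-methylpropanoate | C=C1C(=O)O[C@@H]2[C@H]1C[C@@H](O[Si](C)(C)C(C)(C)C)[C@H](C)[C@@](O)(C(=O)/C=C/C)[C@H]2OC(=O)C(C)C | intermediate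
22 | CNP0123946.1, (3aS,5R,6S,7S,8S,8aR)-7-[(2E)-but-2-enoyl]-5,7-dihydroxy-6-methyl-3-methylidene-2-oxooctahydro-2H-cyclohepta[b]furan-8-yl 2-methylpropanoate | C=C1C(=O)O[C@@H]2[C@H]1C[C@@H](O)[C@H](C)[C@@](O)(C(=O)/C=C/C)[C@H]2OC(=O)C(C)C | target

## Step count and risks

Total step count: 14. Longest linear sequence: 13 steps (steps 1–8 and 10–14 from (R)-carvone); step 9 is a one-step branch.

The three steps most likely to fail:

Step 11 (ring expansion). The ene-dione may be diverted before it rearranges, by 6-endo oxa-Michael closure of the tertiary hydroxyl onto the propenyl ketone. C8a may migrate in competition with C6. The product may scramble by a second acyloin shift (butenoyl migrating from C7 to C8) or by retro-Claisen cleavage. The fallback sets out from 13 and comes back at 21: the same shift is run at the α-keto ester level, where no enone is present and the precedent is closest, and the propenyl ketone is built last by cross-coupling. Lithiated tert-butyl diazoacetate (LiHMDS, THF, −78 °C) should add to 13 to give the diazo ester adduct F1. Dimethyldioxirane should give the α-keto ester F2, which with Sc(OTf)3 should rearrange to the ring-expanded hydroxy keto ester F3. Me4NBH(OAc)3 should then give the diol ester F4, and isobutyric anhydride/DMAP the isobutyrate ester F5. TMSOTf/2,6-lutidine followed by mild aqueous acid should cleave the tert-butyl ester to the acid F6 without loss of the TBS ether. EtSH/EDC should give the S-ethyl thioester F7, and Liebeskind–Srogl coupling with (E)-prop-1-enylboronic acid (Pd2(dba)3, tri(2-furyl)phosphine, CuTC, THF, 50 °C) should give 21.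

Step 12 (directed reduction). Hydride may be delivered to the butenoyl carbonyl, which is also α to the C7 hydroxyl, or to both ketones; conjugate reduction or poor facial control at C8 are further possibilities. The fallback sets out from 19 and comes back at 20: both ketones are reduced 1,2 under Luche conditions (NaBH4, CeCl3·7H2O, MeOH, −78 °C; hydride expected anti to the β butenoyl branch at C8) to the triol F8, and MnO2 in CH2Cl2 then reoxidises only the allylic alcohol.

Step 3 (oxidative lactonisation). The α′-iodo enone may lose HI towards a cross-conjugated dienone and aromatise to a phenol, or iodination may occur from the wrong face and lead to a trans-fused lactone or to none. The fallback sets out from 4 and comes back at 6: the dianion of 4 (LDA, THF, −78 °C) is hydroxylated with 2-(phenylsulfonyl)-3-phenyloxaziridine anti to the side chain to give the trans hydroxy acid F9, and Mitsunobu lactonisation (PPh3, DIAD, THF, 0 °C) closes the lactone with inversion at the carbinol carbon.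

## Further compounds

F1 | step 11 | diazo ester adduct, tert-butyl 2-diazo-2-[7α-hydroxy-5β-(TBS-oxy)-6α-methyl-3-methylidene-2-oxohexahydrobenzofuran-7-yl]acetate | C=C1C(=O)O[C@@H]2[C@H]1C[C@@H](O[Si](C)(C)C(C)(C)C)[C@H](C)[C@@]2(O)C(=[N+]=[N-])C(=O)OC(C)(C)C
F2 | step 11 | α-keto ester, tert-butyl 2-oxo-2-[7α-hydroxy-5β-(TBS-oxy)-6α-methyl-3-methylidene-2-oxohexahydrobenzofuran-7-yl]acetate | C=C1C(=O)O[C@@H]2[C@H]1C[C@@H](O[Si](C)(C)C(C)(C)C)[C@H](C)[C@@]2(O)C(=O)C(=O)OC(C)(C)C
F3 | step 11 | ring-expanded hydroxy keto ester, tert-butyl 7α-hydroxy-5β-(TBS-oxy)-6α-methyl-3-methylidene-2,8-dioxooctahydrocyclohepta[b]furan-7β-carboxylate | C=C1C(=O)O[C@@H]2[C@H]1C[C@@H](O[Si](C)(C)C(C)(C)C)[C@H](C)[C@@](O)(C(=O)OC(C)(C)C)C2=O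
F4 | step 11 | diol ester, tert-butyl 7α,8β-dihydroxy-5β-(TBS-oxy)-6α-methyl-3-methylidene-2-oxooctahydrocyclohepta[b]furan-7β-carboxylate | C=C1C(=O)O[C@@H]2[C@H]1C[C@@H](O[Si](C)(C)C(C)(C)C)[C@H](C)[C@@](O)(C(=O)OC(C)(C)C)[C@H]2O
F5 | step 11 | isobutyrate ester, 8β-isobutyrate of the diol tert-butyl ester | C=C1C(=O)O[C@@H]2[C@H]1C[C@@H](O[Si](C)(C)C(C)(C)C)[C@H](C)[C@@](O)(C(=O)OC(C)(C)C)[C@H]2OC(=O)C(C)C
F6 | step 11 | acid, 7α-hydroxy-8β-(isobutyryloxy)-5β-(TBS-oxy)-6α-methyl-3-methylidene-2-oxooctahydrocyclohepta[b]furan-7β-carboxylic acid | C=C1C(=O)O[C@@H]2[C@H]1C[C@@H](O[Si](C)(C)C(C)(C)C)[C@H](C)[C@@](O)(C(=O)O)[C@H]2OC(=O)C(C)C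
F7 | step 11 | S-ethyl thioester of the acid | C=C1C(=O)O[C@@H]2[C@H]1C[C@@H](O[Si](C)(C)C(C)(C)C)[C@H](C)[C@@](O)(C(=O)SCC)[C@H]2OC(=O)C(C)C
F8 | step 12 | triol, 7β-[(2E)-1-hydroxybut-2-enyl]-7α,8β-dihydroxy-5β-(TBS-oxy)-6α-methyl-3-methylideneoctahydrocyclohepta[b]furan-2-one (side-chain carbinol epimers) | C=C1C(=O)O[C@@H]2[C@H]1C[C@@H](O[Si](C)(C)C(C)(C)C)[C@H](C)[C@@](O)(C(O)/C=C/C)[C@H]2O
F9 | step 3 | trans hydroxy acid, 2-[(1S,6S)-6-hydroxy-4-methyl-5-oxocyclohex-3-en-1-yl]prop-2-enoic acid | O=C1C(C)=CC[C@@H](C(=C)C(=O)O)[C@@H]1O
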